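**Retrosynthetic overview**

1. Endgame: the exocyclic methylene is made last from the ring-A ketone (Takai–Lombardo methylenation). The ArCH2 bond comes from a nickel/photoredox deoxygenative arylation of a neopentyl carbinol with an O-acetylated bromophenol ester.
2. The C-2 methyl stereocenter (cis to both other methyls, the less stable arrangement) comes from a C-2 ketone by Wittig methylenation, ester reduction and hydroxyl-directed hydrogenation on the face of the CH2OH group.
3. Key disconnection: ring B is closed in one operation from a monocyclic β-keto ester of (2-methyl-6-oxocyclohex-1-enyl)methanol. The bond between the two quaternary carbons (C-1–C-8a) forms by intramolecular SN2′ attack of the ester's own enolate, and the C-3–C-4 bond by Michael closure of the acetyl group (traceless-tether [3+3] annulation).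
4. Enabling feature: the enone of ring A carries the CH2–O(acyl) group on its α-carbon and a methyl on its β-carbon, so the allylic C–O bond is β to the ketone. The acyloxy group is therefore both a vinylogous leaving group and the tether that brings its α-carbon onto the β-carbon, and its departure unveils a 2-methylene ketone for the second ring bond.
5. Ring order: ring A is bought (3-methylcyclohex-2-en-1-one), ring B is formed in the key step, the arene is attached afterwards. Locants are those of decahydronaphthalene (C-1 quaternary carbon bearing the one-carbon arm, C-2 ring-B carbonyl/methyl carbon, C-4a ring-fusion CH, C-5 ring-A carbonyl, C-8a angular-methyl carbon).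

Key step: step 4

Remark on the chemistry: the ligand antipode that exposes the enolate face leading to the (1S,8aS) series drawn is the one used.

**Route**

Step 1
Reactants: 1 3-methylcyclohex-2-en-1-one
Product: 2 2-iodo-3-methylcyclohex-2-en-1-one
Conditions: I2 (1.5 equiv), DMAP (0.2 equiv), K2CO3 (1.2 equiv), THF–H2O 1:1, rt
Reagents that add atoms: iodine, II
Why: Amine-catalysed α-iodination of a cyclic enone (conjugate addition of DMAP, iodination of the enolate, elimination), a standard reaction that creates no stereocenter.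

Step 2
Reactants: 2 2-iodo-3-methylcyclohex-2-en-1-one
Product: 3 2-(hydroxymethyl)-3-methylcyclohex-2-en-1-one
Conditions: Bu3SnCH2OH (1.3 equiv), Pd(PPh3)4 (5 mol %), 1,4-dioxane, 90 °C
Reagents that add atoms: (tributylstannyl)methanol, CCCC[Sn](CCCC)(CCCC)CO
Why: Stille coupling of an α-iodoenone with the hydroxymethylstannane puts the CH2OH arm on the α-carbon; no stereocenter is formed.

Step 3
Reactants: 3 2-(hydroxymethyl)-3-methylcyclohex-2-en-1-one; 4 methyl 2-methyl-3-oxobutanoate
Product: 5 (2-methyl-6-oxocyclohex-1-en-1-yl)methyl 2-methyl-3-oxobutanoate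
Conditions: B(OH)3 (10 mol %), toluene, reflux, MeOH distilled off
Reagents that add atoms: none
Why: Boric-acid-catalysed transesterification of a β-keto ester with a primary allylic alcohol works under neutral conditions, so the base-triggered cascade of step 4 cannot start early; the α-carbon of 5 epimerises freely and is left undefined.

Step 4
Reactants: 5 (2-methyl-6-oxocyclohex-1-en-1-yl)methyl 2-methyl-3-oxobutanoate
Product: 9 methyl (1S,4aR,8aS)-1,8a-dimethyl-2,5-dioxodecahydronaphthalene-1-carboxylate, via lactone enolate 6 (not isolated), via methylene keto acid 7 (not isolated), via methylene keto ester 8 (not isolated)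
Conditions: Cu(OTf)2 (10 mol %), 2,2′-(propane-2,2-diyl)bis(4-tert-butyl-4,5-dihydro-1,3-oxazole) (11 mol %; C2-symmetric, in the antipode that leads to the 1S,8aS series), Et3N (1.1 equiv), CH2Cl2, −20 to 0 °C; then MeI (3 equiv), DBU (2.5 equiv), −20 °C to rt
Reagents that add atoms: iodomethane, CI
Why: Proposed new method: the bis(oxazoline) chelate of divalent copper with the 2-methylacetoacetate enolate adds to the β-carbon of the tethered ring-A enone through a chair six-membered (δ-lactone, 6-endo-trig) transition state, and the enolate so formed (6) at once expels the carboxylate (E1cB), an intramolecular SN2′ that joins the two fully substituted carbons and unmasks the 2-methylene ketone acid 7; after O-methylation to 8, DBU forms the acetyl enolate, which closes ring B by a 6-(enolendo)-endo-trig Michael addition onto the exocyclic methylene. The closest known chemistry is the [3+3] annulation of Morita–Baylis–Hillman acetates or carbonates with β-keto esters (SN2′, then Michael), the Carroll rearrangement of allyl acetoacetates (here without loss of CO2) and the enantioselective reactions of bis(oxazoline)–copper enolates of 2-methylacetoacetates; what is new is that the leaving carboxylate is the nucleophile's own ester and so serves as a traceless tether. C-8a and C-1 arise together: the chelated U-shaped enolate places its C-methyl pseudoaxial and its acetyl group pseudoequatorial in the chair, while the ring methyl, cis to the CH2O arm, is pseudoaxial, which puts the ester carbon anti to the angular methyl; the tert-butyl groups of the ligand block one enolate face and so fix the absolute sense. C-4a is set last by protonation of the C-5 enolate on the face away from the angular methyl, which is also the more stable trans ring fusion at this stage (nothing is yet axial at C-2). The step needs the tertiary carbon to attack the hindered β-carbon and not the CH2 group: the tether secures this, because the carboxylate sits on the CH2 and only the β-carbon lies within reach of a six-membered transition state, and in the second closure the acetyl CH3 is the only enolisable carbon that can reach the methylene (the other α-carbon is quaternary).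

Step 5
Reactants: 9 methyl (1S,4aR,8aS)-1,8a-dimethyl-2,5-dioxodecahydronaphthalene-1-carboxylate
Product: 10 methyl (1S,4aR,8aS)-5,5-(ethylenedioxy)-1,8a-dimethyl-2-oxodecahydronaphthalene-1-carboxylate
Conditions: Me3SiOCH2CH2OSiMe3 (1.2 equiv), TMSOTf (5 mol %), CH2Cl2, −78 to −20 °C
Reagents that add atoms: 1,2-bis(trimethylsilyloxy)ethane, C[Si](C)(C)OCCO[Si](C)(C)C
Why: Silyl-transfer ketalisation under kinetic control should take only the C-5 ketone, because the C-2 ketone is flanked by the fully substituted C-1 and is part of the β-keto ester; no stereocenter is touched.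

Step 6
Reactants: 10 methyl (1S,4aR,8aS)-5,5-(ethylenedioxy)-1,8a-dimethyl-2-oxodecahydronaphthalene-1-carboxylate
Product: 11 methyl (1R,4aR,8aS)-5,5-(ethylenedioxy)-1,8a-dimethyl-2-methylidenedecahydronaphthalene-1-carboxylate
Conditions: Ph3PCH3Br (3 equiv), KN(SiMe3)2 (2.8 equiv), toluene, 0 to 90 °C
Reagents that add atoms: methyltriphenylphosphonium bromide, C[P+](c1ccccc1)(c1ccccc1)c1ccccc1.[Br-]
Why: Wittig methylenation of a hindered ketone with alkoxide-free ylide at elevated temperature; C-1 cannot enolise and C-4a is no longer α to a carbonyl, so nothing epimerises (the C-1 descriptor changes only through the priority rules).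

Step 7
Reactants: 11 methyl (1R,4aR,8aS)-5,5-(ethylenedioxy)-1,8a-dimethyl-2-methylidenedecahydronaphthalene-1-carboxylate
Product: 12 [(1R,4aR,8aS)-5,5-(ethylenedioxy)-1,8a-dimethyl-2-methylidenedecahydronaphthalen-1-yl]methanol
Conditions: LiAlH4 (2 equiv), THF, 0 °C to reflux
Reagents that add atoms: none
Why: Hydride reduction of the neopentyl ester to the primary alcohol; ketal and alkene are inert and no stereocenter changes.

Step 8
Reactants: 12 [(1R,4aR,8aS)-5,5-(ethylenedioxy)-1,8a-dimethyl-2-methylidenedecahydronaphthalen-1-yl]methanol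
Product: 13 [(1R,2S,4aR,8aS)-5,5-(ethylenedioxy)-1,2,8a-trimethyldecahydronaphthalen-1-yl]methanol
Conditions: [Ir(cod)(PCy3)(py)]PF6 (5 mol %), H2 (1 atm), CH2Cl2, rt
Reagents that add atoms: none
Why: Hydroxyl-directed homogeneous hydrogenation: iridium bound to the axial CH2OH delivers hydrogen to the alkene face syn to it, so H-2 ends cis to CH2OH and the new C-2 methyl cis to the C-1 and C-8a methyls (a kinetic outcome that the less stable 1,3-diaxial arrangement requires).

Step 9
Reactants: 14 methyl 3-bromo-4-hydroxybenzoate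
Product: 15 methyl 4-acetoxy-3-bromobenzoate
Conditions: Ac2O (1.5 equiv), pyridine, DMAP (cat.), CH2Cl2, rt
Reagents that add atoms: acetic anhydride, CC(=O)OC(C)=O
Why: O-Acetylation masks the acidic phenol during the nickel coupling and can be removed at the end without acid.

Step 10
Reactants: 13 [(1R,2S,4aR,8aS)-5,5-(ethylenedioxy)-1,2,8a-trimethyldecahydronaphthalen-1-yl]methanol; 15 methyl 4-acetoxy-3-bromobenzoate
Product: 17 methyl 4-acetoxy-3-{[(1R,2S,4aR,8aS)-5,5-(ethylenedioxy)-1,2,8a-trimethyldecahydronaphthalen-1-yl]methyl}benzoate, via benzoxazoline adduct 16 (not isolated)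
Conditions: 13, 5,7-di-tert-butyl-3-phenyl-1,3-benzoxazol-3-ium tetrafluoroborate (1.2 equiv), pyridine (1.2 equiv), tBuOMe, rt; then 15 (1.3 equiv), [Ir(ppy)2(dtbbpy)]PF6 (1.5 mol %), NiBr2(dtbbpy) (5 mol %), quinuclidine (1.75 equiv), DMA, blue LEDs, rt
Reagents that add atoms: none
Why: Nickel/photoredox deoxygenative arylation of an alcohol: adduct 16 is oxidised and deprotonated, β-scission releases the primary neopentyl radical and nickel couples it with the aryl bromide; the radical carbon is not stereogenic, C-1 is untouched, and the ketal keeps any alkene or ketone out of reach of the radical.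

Step 11
Reactants: 17 methyl 4-acetoxy-3-{[(1R,2S,4aR,8aS)-5,5-(ethylenedioxy)-1,2,8a-trimethyldecahydronaphthalen-1-yl]methyl}benzoate
Product: 18 methyl 4-acetoxy-3-{[(1R,2S,4aR,8aS)-1,2,8a-trimethyl-5-oxodecahydronaphthalen-1-yl]methyl}benzoate
Conditions: PPTS (0.3 equiv), acetone–H2O 10:1, 50 °C, short reaction time
Reagents that add atoms: water, O
Why: Mild acid hydrolysis of the dioxolane; weak acid and short exposure are chosen because the trans-fused ketone, now carrying the axial C-2 methyl, is probably no longer the more stable C-4a epimer, and the aryl acetate survives.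

Step 12
Reactants: 18 methyl 4-acetoxy-3-{[(1R,2S,4aR,8aS)-1,2,8a-trimethyl-5-oxodecahydronaphthalen-1-yl]methyl}benzoate
Product: 19 methyl 4-acetoxy-3-{[(1R,2S,4aS,8aS)-1,2,8a-trimethyl-5-methylidenedecahydronaphthalen-1-yl]methyl}benzoate
Conditions: Zn, CH2Br2, TiCl4, THF–CH2Cl2, 0 °C to rt
Reagents that add atoms: dibromomethane, BrCBr
Why: Takai–Lombardo methylenation uses a non-basic gem-dimetal reagent that converts the ketone but not the two esters and does not enolise C-4a, so the trans ring fusion is carried into the alkene.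

Step 13
Reactants: 19 methyl 4-acetoxy-3-{[(1R,2S,4aS,8aS)-1,2,8a-trimethyl-5-methylidenedecahydronaphthalen-1-yl]methyl}benzoate
Product: 20 methyl 4-hydroxy-3-{[(1R,2S,4aS,8aS)-1,2,8a-trimethyl-5-methylidenedecahydronaphthalen-1-yl]methyl}benzoate
Conditions: K2CO3 (0.2 equiv), MeOH, 0 °C to rt
Reagents that add atoms: none
Why: Base-catalysed transesterification removes the aryl acetate; the methyl benzoate is unchanged in methanol and the exocyclic alkene never meets acid.

**Compound list**

1 | 3-methylcyclohex-2-en-1-one | CC1=CC(=O)CCC1 | starting material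
2 | 2-iodo-3-methylcyclohex-2-en-1-one | CC1=C(I)C(=O)CCC1 | intermediate
3 | 2-(hydroxymethyl)-3-methylcyclohex-2-en-1-one | CC1=C(CO)C(=O)CCC1 | intermediate
4 | methyl 2-methyl-3-oxobutanoate | COC(=O)C(C)C(C)=O | starting material
5 | (2-methyl-6-oxocyclohex-1-en-1-yl)methyl 2-methyl-3-oxobutanoate (α-carbon not defined, epimerising) | CC(=O)C(C)C(=O)OCC1=C(C)CCCC1=O | intermediate
6 | (4S,4aS)-4-acetyl-4,4a-dimethyloctahydro-1H-isochromene-3,8-dione, δ-lactone Michael adduct present as its C-8 enolate (C-8a not defined) | O=C1CCC[C@@]2(C)C1COC(=O)[C@]2(C)C(C)=O | intermediate (not isolated)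
7 | (2S)-2-methyl-2-[(1S)-1-methyl-2-methylidene-3-oxocyclohexyl]-3-oxobutanoic acid | O=C1CCC[C@@]([C@@](C)(C(C)=O)C(=O)O)(C)C1=C | intermediate (not isolated)
8 | methyl (2S)-2-methyl-2-[(1S)-1-methyl-2-methylidene-3-oxocyclohexyl]-3-oxobutanoate | O=C1CCC[C@@]([C@@](C)(C(C)=O)C(=O)OC)(C)C1=C | intermediate (not isolated)
9 | methyl (1S,4aR,8aS)-1,8a-dimethyl-2,5-dioxodecahydronaphthalene-1-carboxylate (trans-fused; ester anti to the angular methyl) | O=C1CCC[C@@]2(C)[C@H]1CCC(=O)[C@@]2(C)C(=O)OC | intermediate
10 | methyl (1S,4aR,8aS)-5,5-(ethylenedioxy)-1,8a-dimethyl-2-oxodecahydronaphthalene-1-carboxylate | C12(OCCO1)CCC[C@@]3(C)[C@H]2CCC(=O)[C@@]3(C)C(=O)OC | intermediate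
11 | methyl (1R,4aR,8aS)-5,5-(ethylenedioxy)-1,8a-dimethyl-2-methylidenedecahydronaphthalene-1-carboxylate | C12(OCCO1)CCC[C@@]3(C)[C@H]2CCC(=C)[C@@]3(C)C(=O)OC | intermediate
12 | [(1R,4aR,8aS)-5,5-(ethylenedioxy)-1,8a-dimethyl-2-methylidenedecahydronaphthalen-1-yl]methanol | C12(OCCO1)CCC[C@@]3(C)[C@H]2CCC(=C)[C@@]3(C)CO | intermediate
13 | [(1R,2S,4aR,8aS)-5,5-(ethylenedioxy)-1,2,8a-trimethyldecahydronaphthalen-1-yl]methanol | C12(OCCO1)CCC[C@@]3(C)[C@H]2CC[C@H](C)[C@@]3(C)CO | intermediate
14 | methyl 3-bromo-4-hydroxybenzoate | COC(=O)c1ccc(O)c(Br)c1 | starting material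
15 | methyl 4-acetoxy-3-bromobenzoate | COC(=O)c1ccc(OC(C)=O)c(Br)c1 | intermediate
16 | 5,7-di-tert-butyl-3-phenyl-2,3-dihydro-1,3-benzoxazol-2-yl ether of 13 (bound through the CH2O oxygen; C-2 of the heterocycle not defined) | C12(OCCO1)CCC[C@@]3(C)[C@H]2CC[C@H](C)[C@@]3(C)COC4Oc5c(C(C)(C)C)cc(C(C)(C)C)cc5N4c6ccccc6 | intermediate (not isolated)
17 | methyl 4-acetoxy-3-{[(1R,2S,4aR,8aS)-5,5-(ethylenedioxy)-1,2,8a-trimethyldecahydronaphthalen-1-yl]methyl}benzoate | C12(OCCO1)CCC[C@@]3(C)[C@H]2CC[C@H](C)[C@@]3(C)Cc1cc(C(=O)OC)ccc1OC(C)=O | intermediate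
18 | methyl 4-acetoxy-3-{[(1R,2S,4aR,8aS)-1,2,8a-trimethyl-5-oxodecahydronaphthalen-1-yl]methyl}benzoate | O=C1CCC[C@@]2(C)[C@H]1CC[C@H](C)[C@@]2(C)Cc1cc(C(=O)OC)ccc1OC(C)=O | intermediate
19 | methyl 4-acetoxy-3-{[(1R,2S,4aS,8aS)-1,2,8a-trimethyl-5-methylidenedecahydronaphthalen-1-yl]methyl}benzoate | C=C1CCC[C@@]2(C)[C@H]1CC[C@H](C)[C@@]2(C)Cc1cc(C(=O)OC)ccc1OC(C)=O | intermediate
20 | methyl 4-hydroxy-3-{[(1R,2S,4aS,8aS)-1,2,8a-trimethyl-5-methylidenedecahydronaphthalen-1-yl]methyl}benzoate | C=C1CCC[C@@]2(C)[C@H]1CC[C@H](C)[C@@]2(C)Cc1cc(C(=O)OC)ccc1O | target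

**Step count and risks**

Total step count: 13. Longest linear sequence: 12 steps (steps 1–8 and 10–13, from 1); step 9 is a one-step side branch.

Steps most likely to fail:

1. Step 4 (Proposed new method). What may go wrong: weak enantiofacial discrimination at the copper enolate, addition through the non-chelated enolate geometry (which would invert C-1 relative to C-8a), or decarboxylation of the keto acid before it is methylated. Fallback with known reactions, setting out from 3 and returning at 9: 3 is converted with PBr3 (Et2O, 0 °C) into 2-(bromomethyl)-3-methylcyclohex-2-en-1-one F1. The dianion of 4 (NaH, then n-BuLi, THF, 0 °C) is alkylated at its terminal carbon by F1 at −78 °C to give methyl 2-methyl-5-(2-methyl-6-oxocyclohex-1-en-1-yl)-3-oxopentanoate F2. DBU in MeCN closes ring B by intramolecular Michael addition to the racemic diketo ester, that is 9 together with its enantiomer methyl (1R,4aS,8aR)-1,8a-dimethyl-2,5-dioxodecahydronaphthalene-1-carboxylate F3. Ketalisation of the C-5 ketone with (2R,3R)-butane-2,3-diol (PPTS, benzene, reflux) gives the diastereomeric ketals, the (4R,5R)-4,5-dimethyl-1,3-dioxolane of 9 F4 and the (4R,5R)-4,5-dimethyl-1,3-dioxolane of the enantiomer F5, which are separated by chromatography. F4 is hydrolysed (PPTS, wet acetone) to enantiopure 9.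

2. Step 8. What may go wrong: hydrogen delivery to the wrong face, or migration of the exocyclic double bond before reduction. Fallback, setting out from 10 and returning at 13; it brings the methyl carbon in by cross-coupling and creates the stereocenter by reduction of a ring double bond. 10 is converted with KN(SiMe3)2 and PhNTf2 (THF, −78 °C) into the enol triflate methyl (1S,4aR,8aS)-5,5-(ethylenedioxy)-1,8a-dimethyl-2-(trifluoromethanesulfonyloxy)-1,4,4a,5,6,7,8,8a-octahydronaphthalene-1-carboxylate F6. Fe(acac)3-catalysed coupling with MeMgBr (THF–NMP, −30 °C) gives the ring alkene methyl (1R,4aR,8aS)-5,5-(ethylenedioxy)-1,2,8a-trimethyl-1,4,4a,5,6,7,8,8a-octahydronaphthalene-1-carboxylate F7. LiAlH4 gives the homoallylic alcohol [(1R,4aR,8aS)-5,5-(ethylenedioxy)-1,2,8a-trimethyl-1,4,4a,5,6,7,8,8a-octahydronaphthalen-1-yl]methanol F8. Hydroxyl-directed hydrogenation of F8 ([Ir(cod)(PCy3)(py)]PF6, H2, CH2Cl2) gives 13.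

3. Step 10. What may go wrong: slow capture of the hindered neopentyl radical by nickel, leading to reduction of the aryl bromide or of the radical instead of coupling. Fallback with two-electron chemistry, setting out from 13 (and 14) and returning at 17. 13 is oxidised with 1,1,1-triacetoxy-1,2-benziodoxol-3-one (DMP, NaHCO3, CH2Cl2) to (1R,2S,4aR,8aS)-5,5-(ethylenedioxy)-1,2,8a-trimethyldecahydronaphthalene-1-carbaldehyde F9. 14 is deprotonated with MeMgCl and submitted to bromine–magnesium exchange with iPrMgCl·LiCl (THF, −20 to 0 °C) to give the arylmagnesium reagent chloromagnesium 2-(chloromagnesio)-4-(methoxycarbonyl)phenoxide F10. Its addition to F9 gives the benzylic alcohol methyl 4-hydroxy-3-{hydroxy[(1R,2S,4aR,8aS)-5,5-(ethylenedioxy)-1,2,8a-trimethyldecahydronaphthalen-1-yl]methyl}benzoate F11. Hydrogenolysis of the benzylic C–O bond (H2, Pd(OH)2/C, EtOAc–AcOH; no alkene is present at this stage) gives the phenol methyl 4-hydroxy-3-{[(1R,2S,4aR,8aS)-5,5-(ethylenedioxy)-1,2,8a-trimethyldecahydronaphthalen-1-yl]methyl}benzoate F12. Acetylation (Ac2O, pyridine) gives 17.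

**Further compounds**

F1 | step 4 | 2-(bromomethyl)-3-methylcyclohex-2-en-1-one | CC1=C(CBr)C(=O)CCC1
F2 | step 4 | methyl 2-methyl-5-(2-methyl-6-oxocyclohex-1-en-1-yl)-3-oxopentanoate | COC(=O)C(C)C(=O)CCC1=C(C)CCCC1=O
F3 | step 4 | methyl (1R,4aS,8aR)-1,8a-dimethyl-2,5-dioxodecahydronaphthalene-1-carboxylate (enantiomer of 9) | O=C1CCC[C@]2(C)[C@@H]1CCC(=O)[C@]2(C)C(=O)OC
F4 | step 4 | (4R,5R)-4,5-dimethyl-1,3-dioxolane (C-5 ketal) of 9 | C[C@H]1OC2(O[C@@H]1C)CCC[C@@]3(C)[C@H]2CCC(=O)[C@@]3(C)C(=O)OC
F5 | step 4 | (4R,5R)-4,5-dimethyl-1,3-dioxolane (C-5 ketal) of F3 | C[C@H]1OC2(O[C@@H]1C)CCC[C@]3(C)[C@@H]2CCC(=O)[C@]3(C)C(=O)OC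
F6 | step 8 | methyl (1S,4aR,8aS)-5,5-(ethylenedioxy)-1,8a-dimethyl-2-(trifluoromethanesulfonyloxy)-1,4,4a,5,6,7,8,8a-octahydronaphthalene-1-carboxylate | C12(OCCO1)CCC[C@@]3(C)[C@H]2CC=C(OS(=O)(=O)C(F)(F)F)[C@@]3(C)C(=O)OC
F7 | step 8 | methyl (1R,4aR,8aS)-5,5-(ethylenedioxy)-1,2,8a-trimethyl-1,4,4a,5,6,7,8,8a-octahydronaphthalene-1-carboxylate | C12(OCCO1)CCC[C@@]3(C)[C@H]2CC=C(C)[C@@]3(C)C(=O)OC
F8 | step 8 | [(1R,4aR,8aS)-5,5-(ethylenedioxy)-1,2,8a-trimethyl-1,4,4a,5,6,7,8,8a-octahydronaphthalen-1-yl]methanol | C12(OCCO1)CCC[C@@]3(C)[C@H]2CC=C(C)[C@@]3(C)CO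
F9 | step 10 | (1R,2S,4aR,8aS)-5,5-(ethylenedioxy)-1,2,8a-trimethyldecahydronaphthalene-1-carbaldehyde | C12(OCCO1)CCC[C@@]3(C)[C@H]2CC[C@H](C)[C@@]3(C)C=O
F10 | step 10 | chloromagnesium 2-(chloromagnesio)-4-(methoxycarbonyl)phenoxide (made in the flask from 14) | COC(=O)c1ccc(O[Mg]Cl)c([Mg]Cl)c1
F11 | step 10 | methyl 4-hydroxy-3-{hydroxy[(1R,2S,4aR,8aS)-5,5-(ethylenedioxy)-1,2,8a-trimethyldecahydronaphthalen-1-yl]methyl}benzoate (both carbinol epimers) | C12(OCCO1)CCC[C@@]3(C)[C@H]2CC[C@H](C)[C@@]3(C)C(O)c1cc(C(=O)OC)ccc1O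
F12 | step 10 | methyl 4-hydroxy-3-{[(1R,2S,4aR,8aS)-5,5-(ethylenedioxy)-1,2,8a-trimethyldecahydronaphthalen-1-yl]methyl}benzoate | C12(OCCO1)CCC[C@@]3(C)[C@H]2CC[C@H](C)[C@@]3(C)Cc1cc(C(=O)OC)ccc1O
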